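(The data were generated by integration with constants of no real substance; noise was put on by code.)

What holds still from Friday's flask to Monday's is the percent read at a given charged [partner]: both flasks stand at 0 °C with [partner] of 18.0 mM and 18.0 mM, and although Monday's carries half the starting material, they read 8.4% and 9.0% at 20.0 h. So we scale the slope by [partner] and not by the starting material.

| setting | Friday's | Sunday's | Monday's | teal | blue |
|---|---|---|---|---|---|
| starting material | 18 mM | 18 mM | 9 mM | 18 mM | 18 mM |
| partner | 1 equiv | 1.5 equiv | 2 equiv | 2.00 equiv | 2.00 equiv |
| temperature | 0 °C | 11 °C | 0 °C | 5 °C | 5 °C |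
| remark | run made earlier | run made earlier | run made earlier |  |  |
| time |  |  |  | 60 h | 30 h |

| run | time / h | target / % |
|---|---|---|
| Friday's | 1.33 | 1.4 |
| Friday's | 4.00 | 1.1 |
| Friday's | 6.00 | 1.1 |
| Friday's | 10.0 | 4.2 |
| Friday's | 15.0 | 4.7 |
| Friday's | 20.0 | 8.4 |
| Sunday's | 3.00 | 5.7 |
| Sunday's | 6.00 | 13.0 |
| Sunday's | 10.0 | 20.3 |
| Sunday's | 12.0 | 22.7 |
| Sunday's | 15.0 | 26.9 |
| Sunday's | 20.0 | 30.5 |
| Monday's | 1.50 | 0.4 |
| Monday's | 5.00 | 0.6 |
| Monday's | 8.00 | 1.9 |
| Monday's | 12.0 | 4.4 |
| Monday's | 20.0 | 9.0 |

(each reading ± 0.5 percentage points)

1. which one finishes higher in amount of target, in percent of the starting material charged ("neither" within 2 percentage points) (teal / blue / neither)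
2. amount of target at the end, in percent of the starting material charged, teal
3. amount of target at the end, in percent of the starting material charged, blue

We draw the curve from Sunday's flask. Its readings climb at 0.0217 /h, as a fraction of the charge, over the first 6.00 h, and then their step from 10.0 h to 20.0 h is about half the step before, which for a first-order rise means a level, read from these scattered points, of 40.8%. Per unit of [partner], Sunday's slope is 2.77 times Friday's later slope, and since 5 °C lies near the middle of 0 °C and 11 °C, we take the square root of that factor for the step down from Sunday's temperature.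

Teal and blue are the same flask, read at different times. At [partner] of 36.0 mM we reckon its starting slope at 0.0174 /h, and we assume Sunday's level carries over. That starting line crosses the level at the knee time, 23.5 h, the time constant of the rise. Blue stops 1.28 knee times out and teal, read twice as late, 2.55, so our own reckoning gives 29.4% for blue and 37.6% for teal.

The forecast names teal, with 36% (25% to 50%) for teal and 26% (18% to 35%) for blue, a little below our figures: “Product decay is the main risk, but teal is favoured.”

The flasks give teal: 35.5% for teal and 28.1% for blue.

    partner + intermediate C → side product (k = 2.60 /M/h, Ea = 53.0 kJ/mol)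
    intermediate B → intermediate C (k = 0.120 /h, Ea = 84.0 kJ/mol)
    partner → decomposed reagent (k = 0.0130 /h, Ea = 101 kJ/mol)
    partner + intermediate C ⇌ intermediate D (K = 42.0 /M, k = 3.10 /M/h, Ea = 64.0 kJ/mol, ΔH = −4.00 kJ/mol)
    starting material + partner → intermediate B (k = 3.90 /M/h, Ea = 57.0 kJ/mol)
    partner + intermediate A → target (k = 2.30 /M/h, Ea = 70.0 kJ/mol)
    starting material → intermediate A (k = 0.0990 /h, Ea = 81.0 kJ/mol)
    (constants at 5 °C)

Teal has not come to rest at 60 h: our curve still leaves 3.2 percentage points to the level, and teal left ten times as long, to 600 h, holds 40.8% of target, a further 5.3 points. From 60 h to 600 h intermediate A in teal falls from 12.9% to 7.73% and the partner from 13% to 0%, and target in teal, which stood at 28.1% at 30.0 h, goes on rising, so the product decay the forecast named as a risk does not show in teal's target. Blue read at 12 h stands 0.511 of a knee time out, which gives 16.3%; that flask holds 14.8% of target.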